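3 questions stand on this flask, and the second, the excess in the product, can be estimated from the runs without any rate constant.

| setting | spring | dusk | flask |
|---|---|---|---|
| left-handed substrate | 0.17 M | 0.17 M | 0.17 M |
| right-handed substrate | 0.17 M | 0.17 M | 0.17 M |
| reagent | 1.1 equiv | 1.1 equiv | 1.10 equiv |
| free catalyst | 0.17 mol% | 0.17 mol% | 0.17 mol% |
| impurity | 0.055 mM | 0.083 mM | 0.11 mM |
| added ligand | 0.32 mM | 0.32 mM | 0.32 mM |
| remark | run made earlier | run made earlier |  |
| time |  |  | 2.0 h |

| run | time / min | left-handed substrate / % | right-handed substrate / % | left-handed product / % |
|---|---|---|---|---|
| spring | 6.00 | 49.0 | 48.2 | 3.3 |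
| spring | 20.0 | 45.8 | 49.8 | 5.7 |
| spring | 30.0 | 41.8 | 50.9 | 9.4 |
| spring | 50.0 | 36.0 | 47.0 | 12.7 |
| spring | 80.0 | 35.7 | 45.4 | 20.8 |
| dusk | 6.00 | 47.5 | 51.0 | 0.7 |
| dusk | 20.0 | 45.9 | 52.2 | 6.9 |
| dusk | 30.0 | 43.4 | 48.0 | 7.9 |
| dusk | 50.0 | 39.6 | 47.6 | 11.8 |
| dusk | 80.0 | 36.5 | 45.2 | 18.7 |

(readings scatter by 1 percentage point)

1. part of the left-handed substrate and right-handed substrate charged together that has reacted at 2.0 h
2. excess of left-handed product over right-handed product in the product at 2.0 h
3. excess of right-handed substrate over left-handed substrate among what is left of the two at 2.0 h

- free catalyst is single-handed; left-handed substrate and right-handed substrate are mirror images of each other, charged as a racemate, each of them at the stated concentration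
- an excess is the difference of the two amounts in percent of their sum
- an excess is below zero if the other one leads

Two of us read the spring and dusk runs differently. The first holds a plain kinetic resolution: each substrate leaves for its own product, so the two falls compare the two rates. By 80.0 min the runs together have lost 28 percentage points of left-handed substrate and 9.4 points of right-handed substrate. On this view right-handed product is 0.338 of left-handed product, an excess of 49.5 %.

The second holds a dynamic kinetic resolution: right-handed substrate leaves by turning into its mirror image, so its fall says little about product. Right-handed product was not read, but the balance gives it: the gap is the whole charge less [left-handed substrate], [right-handed substrate] and [left-handed product]. I take the wrong-hand ratio as summed gap over summed [left-handed product]. A catalyst without preference is the zero of the scale, with ratio 1 and excess 0; in general the excess is (1 − ratio)/(1 + ratio). I pool both runs despite their different impurity, assuming the amount of free catalyst cancels in the ratio.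

The gaps sum to −4.4 points, with a scatter of 5.5 points, while [left-handed product] sums to 98 points. The first view needs a gap sum of 33 points, which is more than the runs show. Two standard deviations above the reading give my upper estimate of the wrong-hand ratio, 0.0670, so I commit to an excess of about 87.5 % or more. The first view keeps its ground on c: turning one substrate into the other leaves their sum unchanged, so that fall reads the same under both views.

The forecast takes the first side, "The right-handed substrate falls more slowly", and gives 24.3 %, 54 % and 17.3 %. The flask gives 21.9 %, 89.9 % and 11.6 %, so the excess stands above my estimate of 87.5 %.

    left-handed substrate ⇌ right-handed substrate (k = 1.05 × 10⁻⁴ s⁻¹)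
    free catalyst + impurity → spent catalyst (k = 338 M⁻¹ s⁻¹)
    free catalyst + added ligand ⇌ idle complex, settled at all times (K = 3270 M⁻¹)
    reagent + free catalyst + right-handed substrate → free catalyst + right-handed product (k = 0.224 M⁻² s⁻¹)
    reagent + free catalyst + left-handed substrate → free catalyst + left-handed product (k = 4.87 M⁻² s⁻¹)

At 2.00 h the flask holds 1.11 % right-handed product against 20.8 % left-handed product, a ratio of 0.0534, under my upper estimate of 0.0670. The neighbour charged with 5.4 × 10⁻⁴ M of added ligand keeps less free catalyst at that time, 25.6 % against 34.6 % of the catalyst charged. With free catalyst taken to cancel in the ratio, the same reckoning gives that neighbour the same estimate of 87.5 % or more. That neighbour holds 0.879 % right-handed product against 17.0 % left-handed product, a ratio of 0.0517, about that of the flask. Its c falls to 17.9 %, while its excess stands at 90.2 %.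

The numbers in the tables were computed from invented constants; noise was put on by code.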